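**Plan**

- Numbering and cuts: the oxolane is numbered O1, C2 (ring A, guaiacyl), C3 (CH2OH), C4 (bears the Cα carbinol with ring B, catechol), C5 (CH2). Going backwards, the three O-benzyl groups are removed, C3–CH2OH returns to an ester and Cα–OH to a ketone, the ketone is masked as a 1-arylvinyl group, and O1–C2 and C3–C4 are then cut together.
- Enabling feature: O1–C2 and C3–C4 lie opposite each other in the ring. The three-atom unit O1–C5–C4 (a vinyl epoxide opened by palladium, with ring B on the central allyl carbon) can therefore add across a C2=C3 acceptor (the ring A arylidene Meldrum's acid).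
- Forward order: a Knoevenagel condensation gives the acceptor, and the racemic 2-(1-arylvinyl)oxirane is made in four steps from 3,4-bis(benzyloxy)benzaldehyde. The fragments are joined and the oxolane, the only ring made, closes in one operation. The Meldrum's acid unit is then cut down to one ester, the alkene is cleaved to the ketone, and two reductions and a hydrogenolysis finish the route.
- Stereochemistry: C2 and C4 (cis) come from the ligand-controlled cycloaddition of the racemic epoxide (dynamic kinetic asymmetric transformation). C3 comes from base equilibration of the ester to the all-trans isomer. Cα comes from Felkin–Anh hydride addition under control of C4.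
- Design choices: Meldrum's acid is used rather than a dialkyl malonate as the activating group, because an electron-rich arylidene needs the extra electrophilicity and one carboxyl then leaves under mild conditions. The phenols are carried as benzyl ethers because several steps are basic.

Key step: step 6

Assumption: the DACH-phenyl diphosphine, N,N'-(trans-cyclohexane-1,2-diyl)bis[2-(diphenylphosphanyl)benzamide], is taken to be the enantiomer that favours the (1R,4S) adduct 9.

**Route**

Step 1
Reactants: 1 4-(benzyloxy)-3-methoxybenzaldehyde (O-benzylvanillin); 2 Meldrum's acid (2,2-dimethyl-1,3-dioxane-4,6-dione)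
Product: 3 5-{[4-(benzyloxy)-3-methoxyphenyl]methylidene}-2,2-dimethyl-1,3-dioxane-4,6-dione
Conditions: pyrrolidine (10 mol %), AcOH (10 mol %), toluene, rt
Reagents that add atoms: none
Why: Knoevenagel condensation of the acidic Meldrum's acid with an aromatic aldehyde under pyrrolidinium acetate catalysis should give the crystalline arylidene derivative; no stereocentre is formed.

Step 2
Reactants: 4 3,4-bis(benzyloxy)benzaldehyde
Product: 5 rac-1-[3,4-bis(benzyloxy)phenyl]prop-2-en-1-ol
Conditions: CH2=CHMgBr, THF, −78 to 0 °C; then H2O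
Reagents that add atoms: vinylmagnesium bromide, C=C[Mg]Br
Why: Grignard 1,2-addition to the aromatic aldehyde should give the allylic benzylic alcohol, whose racemic stereocentre is removed in the next step.

Step 3
Reactants: 5 rac-1-[3,4-bis(benzyloxy)phenyl]prop-2-en-1-ol
Product: 6 1-[3,4-bis(benzyloxy)phenyl]prop-2-en-1-one
Conditions: activated MnO2 (excess), CH2Cl2, rt; used at once
Reagents that add atoms: none
Why: MnO2 oxidation of an allylic benzylic alcohol is selective and neutral, and the aryl vinyl ketone is carried on directly because such enones polymerise on standing.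

Step 4
Reactants: 6 1-[3,4-bis(benzyloxy)phenyl]prop-2-en-1-one
Product: 7 rac-[3,4-bis(benzyloxy)phenyl](oxiran-2-yl)methanone
Conditions: t-BuOOH (in decane), benzyltrimethylammonium hydroxide (cat.), THF, 0 °C
Reagents that add atoms: tert-butyl hydroperoxide, CC(C)(C)OO
Why: Weitz–Scheffer nucleophilic epoxidation, in which the tert-butylperoxide anion adds to the enone in conjugate fashion and the enolate closes the oxirane with loss of tert-butoxide; the new stereocentre is racemic, which is what the key step requires.

Step 5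
Reactants: 7 rac-[3,4-bis(benzyloxy)phenyl](oxiran-2-yl)methanone
Product: 8 rac-2-{1-[3,4-bis(benzyloxy)phenyl]ethenyl}oxirane
Conditions: Ph3PCH3Br, KN(SiMe3)2, THF, 0 °C; then 7, −78 to 0 °C; chromatography on Et3N-treated silica
Reagents that add atoms: methyltriphenylphosphonium bromide, C[P+](c1ccccc1)(c1ccccc1)c1ccccc1.[Br-]
Why: Wittig methylenation of the α,β-epoxy ketone at low temperature should convert the carbonyl into the 1,1-disubstituted alkene faster than the ylide opens the oxirane, and the oxirane stereocentre (racemic) is not touched.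

Step 6
Reactants: 3 5-{[4-(benzyloxy)-3-methoxyphenyl]methylidene}-2,2-dimethyl-1,3-dioxane-4,6-dione; 8 rac-2-{1-[3,4-bis(benzyloxy)phenyl]ethenyl}oxirane (1.3 equiv)
Product: 9 (1R,4S)-1-[4-(benzyloxy)-3-methoxyphenyl]-4-{1-[3,4-bis(benzyloxy)phenyl]ethenyl}-8,8-dimethyl-2,7,9-trioxaspiro[4.5]decane-6,10-dione (spiro positions 1, 2, 3, 4 and 5 are C2, O1, C5, C4 and C3 of the target oxolane)
Conditions: Pd2(dba)3·CHCl3 (2.5 mol %), DACH-phenyl diphosphine (7.5 mol %, the antipode that leads to the (1R,4S) adduct), degassed THF, 0 °C to rt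
Reagents that add atoms: none
Why: Zerovalent palladium ionises the allylic C–O bond of 8 to a zwitterionic 2-aryl-π-allylpalladium alkoxide, whose oxygen adds reversibly to the benzylic β-carbon of 3 (oxa-Michael addition, O1–C2) and whose Meldrum's acid carbanion then attacks the neighbouring allyl terminus anti to the metal (C3–C4) and releases the catalyst. The closest known reaction type is the palladium-catalysed formal [3+2] cycloaddition of vinyl epoxides and of the related vinylcyclopropanes and vinylethylene carbonates with doubly activated alkenes such as arylidene malononitriles and alkylidene Meldrum's acids, which has been run enantioselectively on racemic precursors. The oxolane closes by 5-exo attack of the stabilised carbanion on the proximal allyl terminus, which leaves the 1-arylvinyl group outside the ring and is preferred over 7-endo attack at the CH2 terminus. C4 is controlled by the chiral ligand, because the π-allyl complexes from the two enantiomers of 8 interconvert by π–σ–π isomerisation through the unsubstituted CH2 terminus faster than they are alkylated, so the ligand decides which allyl face the carbanion attacks (dynamic kinetic asymmetric transformation). C2 is set relative to C4 in the ring-closing transition state, since the oxa-Michael adducts equilibrate and the closure with ring A and the arylvinyl group both pseudo-equatorial (2,4-cis) should be the lower one. The step needs acceptor reactivity, 5- over 7-ring regioselectivity and cis selectivity: the Meldrum's acid unit makes the electron-rich arylidene electrophilic enough for the alkoxide and gives a soft, non-basic carbanion for the allylic alkylation, its local symmetry keeps C3 from becoming a stereocentre here, and the short tether between carbanion and allyl terminus secures the five-membered ring.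

Step 7
Reactants: 9 (1R,4S)-spiro cycloadduct
Product: 11 methyl (2S,4R)-2-[4-(benzyloxy)-3-methoxyphenyl]-4-{1-[3,4-bis(benzyloxy)phenyl]ethenyl}oxolane-3-carboxylate (both C3 epimers), via malonic half-ester acid 10 (not isolated)
Conditions: NaOMe (1.5 equiv), MeOH–THF, 0 °C to rt; AcOH to neutrality, evaporate; pyridine, 100 °C
Reagents that add atoms: sodium methoxide, [Na+].[O-]C
Why: Methoxide opens the electrophilic dioxanedione at one carbonyl with loss of acetone to the malonic half-ester salt, and after acidification the half-acid 10 loses CO2 in hot pyridine (malonic half-ester decarboxylation); protonation of the ester enol is not selective, so C3 is left as a mixture for step 8 while C2 and C4 are untouched.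

Step 8
Reactants: 11 methyl (2S,4R)-2-aryl-4-(1-arylethenyl)oxolane-3-carboxylate (both C3 epimers)
Product: 12 methyl (2S,3S,4R)-2-[4-(benzyloxy)-3-methoxyphenyl]-4-{1-[3,4-bis(benzyloxy)phenyl]ethenyl}oxolane-3-carboxylate
Conditions: NaOMe (0.3 equiv), MeOH–THF, 40 °C
Reagents that add atoms: none
Why: Base-mediated epimerisation through the ester enolate, in which C3 is the only acidic position and equilibration should place the ester trans to both of its cis-related neighbours (ring A at C2, arylvinyl at C4), while β-elimination of O1 would be the reverse of a 5-endo-trig closure and is stereoelectronically slow.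

Step 9
Reactants: 12 methyl (2S,3S,4R)-2-aryl-4-(1-arylethenyl)oxolane-3-carboxylate
Product: 14 methyl (2S,3S,4S)-2-[4-(benzyloxy)-3-methoxyphenyl]-4-[3,4-bis(benzyloxy)benzoyl]oxolane-3-carboxylate, via vicinal diol 13 (not isolated)
Conditions: OsO4 (2 mol %), NaIO4 (4 equiv), 2,6-lutidine (2 equiv), 1,4-dioxane–H2O, rt
Reagents that add atoms: osmium tetroxide, O=[Os](=O)(=O)=O; sodium periodate, [Na+].[O-]I(=O)(=O)=O
Why: Lemieux–Johnson oxidation, in which OsO4 dihydroxylates the electron-rich 1,1-disubstituted alkene and periodate cleaves the diol 13 to the aryl ketone and formaldehyde, is buffered by 2,6-lutidine and should leave the benzyl ethers, the ester and the three ring stereocentres untouched.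

Step 10
Reactants: 14 methyl (2S,3S,4S)-2-aryl-4-aroyloxolane-3-carboxylate
Product: 15 methyl (2S,3S,4S)-2-[4-(benzyloxy)-3-methoxyphenyl]-4-{(R)-[3,4-bis(benzyloxy)phenyl](hydroxy)methyl}oxolane-3-carboxylate
Conditions: LiBH(s-Bu)3 (1.3 equiv), THF, −78 °C; then H2O
Reagents that add atoms: none
Why: Felkin–Anh reduction of the α-branched aryl ketone by a bulky trialkylborohydride, with the more substituted ring carbon C3 anti to the incoming hydride and C4–H on its flank, should deliver hydride to the Si face and give the (R)-carbinol (a chelate through O1 would expose the same face), and the ester is not reduced at −78 °C.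

Step 11
Reactants: 15 methyl (2S,3S,4S)-2-aryl-4-[(R)-aryl(hydroxy)methyl]oxolane-3-carboxylate
Product: 16 {(2S,3R,4S)-2-[4-(benzyloxy)-3-methoxyphenyl]-4-{(R)-[3,4-bis(benzyloxy)phenyl](hydroxy)methyl}oxolan-3-yl}methanol
Conditions: LiAlH4, THF, 0 °C; then H2O, aq NaOH, H2O
Reagents that add atoms: none
Why: LiAlH4 reduction of the methyl ester to the primary alcohol, during which the benzylic alkoxide, the aryl benzyl ethers and the oxolane are inert and no stereocentre is affected.

Step 12
Reactants: 16 tribenzyl ether of the target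
Product: 17 {(2S,3R,4S)-4-[(R)-(3,4-dihydroxyphenyl)(hydroxy)methyl]-2-(4-hydroxy-3-methoxyphenyl)oxolan-3-yl}methanol (CNP0197133.1)
Conditions: H2 (1 atm), 10% Pd/C, EtOAc–MeOH, rt, stopped at full debenzylation
Reagents that add atoms: none
Why: Catalytic hydrogenolysis of aryl benzyl ethers over Pd/C under neutral conditions is much faster than cleavage of the benzylic C–O bonds at Cα and C2, so the three phenols should be freed without touching the stereocentres.

**Compound list**

1 | 4-(benzyloxy)-3-methoxybenzaldehyde | COc1cc(C=O)ccc1OCc1ccccc1 | starting material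
2 | Meldrum's acid (2,2-dimethyl-1,3-dioxane-4,6-dione) | CC1(C)OC(=O)CC(=O)O1 | starting material
3 | 5-{[4-(benzyloxy)-3-methoxyphenyl]methylidene}-2,2-dimethyl-1,3-dioxane-4,6-dione | COc1cc(C=C2C(=O)OC(C)(C)OC2=O)ccc1OCc1ccccc1 | intermediate
4 | 3,4-bis(benzyloxy)benzaldehyde | O=Cc1ccc(OCc2ccccc2)c(OCc2ccccc2)c1 | starting material
5 | rac-1-[3,4-bis(benzyloxy)phenyl]prop-2-en-1-ol | C=CC(O)c1ccc(OCc2ccccc2)c(OCc2ccccc2)c1 | intermediate
6 | 1-[3,4-bis(benzyloxy)phenyl]prop-2-en-1-one | C=CC(=O)c1ccc(OCc2ccccc2)c(OCc2ccccc2)c1 | intermediate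
7 | rac-[3,4-bis(benzyloxy)phenyl](oxiran-2-yl)methanone | O=C(C1CO1)c1ccc(OCc2ccccc2)c(OCc2ccccc2)c1 | intermediate
8 | rac-2-{1-[3,4-bis(benzyloxy)phenyl]ethenyl}oxirane | C=C(C1CO1)c1ccc(OCc2ccccc2)c(OCc2ccccc2)c1 | intermediate
9 | (1R,4S)-1-[4-(benzyloxy)-3-methoxyphenyl]-4-{1-[3,4-bis(benzyloxy)phenyl]ethenyl}-8,8-dimethyl-2,7,9-trioxaspiro[4.5]decane-6,10-dione | COc1cc([C@H]2OC[C@@H](C(=C)c3ccc(OCc4ccccc4)c(OCc4ccccc4)c3)C25C(=O)OC(C)(C)OC5=O)ccc1OCc1ccccc1 | intermediate
10 | (2R,4S)-2-[4-(benzyloxy)-3-methoxyphenyl]-4-{1-[3,4-bis(benzyloxy)phenyl]ethenyl}-3-(methoxycarbonyl)oxolane-3-carboxylic acid (both C3 epimers) | COc1cc([C@H]2OC[C@@H](C(=C)c3ccc(OCc4ccccc4)c(OCc4ccccc4)c3)C2(C(=O)O)C(=O)OC)ccc1OCc1ccccc1 | intermediate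
11 | methyl (2S,4R)-2-[4-(benzyloxy)-3-methoxyphenyl]-4-{1-[3,4-bis(benzyloxy)phenyl]ethenyl}oxolane-3-carboxylate (both C3 epimers) | COc1cc([C@H]2OC[C@@H](C(=C)c3ccc(OCc4ccccc4)c(OCc4ccccc4)c3)C2C(=O)OC)ccc1OCc1ccccc1 | intermediate
12 | methyl (2S,3S,4R)-2-[4-(benzyloxy)-3-methoxyphenyl]-4-{1-[3,4-bis(benzyloxy)phenyl]ethenyl}oxolane-3-carboxylate | COc1cc([C@H]2OC[C@@H](C(=C)c3ccc(OCc4ccccc4)c(OCc4ccccc4)c3)[C@@H]2C(=O)OC)ccc1OCc1ccccc1 | intermediate
13 | methyl (2S,3S,4S)-2-[4-(benzyloxy)-3-methoxyphenyl]-4-{1-[3,4-bis(benzyloxy)phenyl]-1,2-dihydroxyethyl}oxolane-3-carboxylate (both carbinol epimers) | COc1cc([C@H]2OC[C@@H](C(O)(CO)c3ccc(OCc4ccccc4)c(OCc4ccccc4)c3)[C@@H]2C(=O)OC)ccc1OCc1ccccc1 | intermediate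
14 | methyl (2S,3S,4S)-2-[4-(benzyloxy)-3-methoxyphenyl]-4-[3,4-bis(benzyloxy)benzoyl]oxolane-3-carboxylate | COc1cc([C@H]2OC[C@@H](C(=O)c3ccc(OCc4ccccc4)c(OCc4ccccc4)c3)[C@@H]2C(=O)OC)ccc1OCc1ccccc1 | intermediate
15 | methyl (2S,3S,4S)-2-[4-(benzyloxy)-3-methoxyphenyl]-4-{(R)-[3,4-bis(benzyloxy)phenyl](hydroxy)methyl}oxolane-3-carboxylate | COc1cc([C@H]2OC[C@@H]([C@@H](O)c3ccc(OCc4ccccc4)c(OCc4ccccc4)c3)[C@@H]2C(=O)OC)ccc1OCc1ccccc1 | intermediate
16 | {(2S,3R,4S)-2-[4-(benzyloxy)-3-methoxyphenyl]-4-{(R)-[3,4-bis(benzyloxy)phenyl](hydroxy)methyl}oxolan-3-yl}methanol | COc1cc([C@H]2OC[C@@H]([C@@H](O)c3ccc(OCc4ccccc4)c(OCc4ccccc4)c3)[C@@H]2CO)ccc1OCc1ccccc1 | intermediate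
17 | {(2S,3R,4S)-4-[(R)-(3,4-dihydroxyphenyl)(hydroxy)methyl]-2-(4-hydroxy-3-methoxyphenyl)oxolan-3-yl}methanol | COc1cc([C@H]2OC[C@@H]([C@@H](O)c3ccc(O)c(O)c3)[C@@H]2CO)ccc1O | target

**Step count and risks**

Total step count: 12. Longest linear sequence: 11 (steps 2 to 12).

Step 6 carries the most risk. The zwitterion may isomerise or oligomerise before it is trapped, the ligand may discriminate poorly between the interconverting allyl complexes, or closure may leak to the 2,4-trans ring. The fallback sets out from 8. Halide-catalysed insertion of carbon dioxide (CO2 at 1 atm, Bu4NBr, 60 °C) should give the bench-stable cyclic carbonate rac-4-{1-[3,4-bis(benzyloxy)phenyl]ethenyl}-1,3-dioxolan-2-one F1, which releases the same zwitterion on decarboxylation. Its cycloaddition with 3 under Pd2(dba)3·CHCl3 and a chiral BINOL-derived phosphoramidite, the known decarboxylative cycloaddition of vinylethylene carbonates with Michael acceptors, comes back to the route at 9.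

Step 10 may suffer from poor facial selectivity if the two ring carbons flanking C4 do not differ enough in size for the hydride to distinguish the carbonyl faces. The fallback sets out from 14 and moves the control from the substrate to a chiral catalyst. A Corey–Bakshi–Shibata reduction with BH3·SMe2 and the (S)-2-methyl-oxazaborolidine derived from diphenylprolinol, whose usual sense for aryl ketones (aryl as the large group) leads to the (R)-carbinol, comes back to the route at 15. It makes no new compound (entry F0).

Step 12 may over-reduce, with hydrogenolysis of the benzylic C–O bond at Cα (para to a phenol once it is freed) or of the C2–O1 bond competing with debenzylation. The fallback sets out from 14, where no benzylic alcohol is present yet, and exchanges the protecting groups: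
- Hydrogenolysis (H2, Pd/C, EtOAc) should give methyl (2S,3S,4S)-4-(3,4-dihydroxybenzoyl)-2-(4-hydroxy-3-methoxyphenyl)oxolane-3-carboxylate F2.
- TBSCl and imidazole in DMF convert it into methyl (2S,3S,4S)-4-[3,4-bis(tert-butyldimethylsilyloxy)benzoyl]-2-[4-(tert-butyldimethylsilyloxy)-3-methoxyphenyl]oxolane-3-carboxylate F3.
- LiBH(s-Bu)3 at −78 °C, as in step 10, gives methyl (2S,3S,4S)-4-{(R)-[3,4-bis(tert-butyldimethylsilyloxy)phenyl](hydroxy)methyl}-2-[4-(tert-butyldimethylsilyloxy)-3-methoxyphenyl]oxolane-3-carboxylate F4.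
- LiBH4 in THF–MeOH reduces the ester to {(2S,3R,4S)-4-{(R)-[3,4-bis(tert-butyldimethylsilyloxy)phenyl](hydroxy)methyl}-2-[4-(tert-butyldimethylsilyloxy)-3-methoxyphenyl]oxolan-3-yl}methanol F5.
- Bu4NF buffered with AcOH in THF at 0 °C removes the silyl groups and comes back to the route at 17.

**Further compounds**

F1 | step 6 | rac-4-{1-[3,4-bis(benzyloxy)phenyl]ethenyl}-1,3-dioxolan-2-one | C=C(C1COC(=O)O1)c1ccc(OCc2ccccc2)c(OCc2ccccc2)c1
F0 | step 10 | none | none
F2 | step 12 | methyl (2S,3S,4S)-4-(3,4-dihydroxybenzoyl)-2-(4-hydroxy-3-methoxyphenyl)oxolane-3-carboxylate | COc1cc([C@H]2OC[C@@H](C(=O)c3ccc(O)c(O)c3)[C@@H]2C(=O)OC)ccc1O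
F3 | step 12 | methyl (2S,3S,4S)-4-[3,4-bis(tert-butyldimethylsilyloxy)benzoyl]-2-[4-(tert-butyldimethylsilyloxy)-3-methoxyphenyl]oxolane-3-carboxylate | COc1cc([C@H]2OC[C@@H](C(=O)c3ccc(O[Si](C)(C)C(C)(C)C)c(O[Si](C)(C)C(C)(C)C)c3)[C@@H]2C(=O)OC)ccc1O[Si](C)(C)C(C)(C)C
F4 | step 12 | methyl (2S,3S,4S)-4-{(R)-[3,4-bis(tert-butyldimethylsilyloxy)phenyl](hydroxy)methyl}-2-[4-(tert-butyldimethylsilyloxy)-3-methoxyphenyl]oxolane-3-carboxylate | COc1cc([C@H]2OC[C@@H]([C@@H](O)c3ccc(O[Si](C)(C)C(C)(C)C)c(O[Si](C)(C)C(C)(C)C)c3)[C@@H]2C(=O)OC)ccc1O[Si](C)(C)C(C)(C)C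
F5 | step 12 | {(2S,3R,4S)-4-{(R)-[3,4-bis(tert-butyldimethylsilyloxy)phenyl](hydroxy)methyl}-2-[4-(tert-butyldimethylsilyloxy)-3-methoxyphenyl]oxolan-3-yl}methanol | COc1cc([C@H]2OC[C@@H]([C@@H](O)c3ccc(O[Si](C)(C)C(C)(C)C)c(O[Si](C)(C)C(C)(C)C)c3)[C@@H]2CO)ccc1O[Si](C)(C)C(C)(C)C
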